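**Strategy.** Locants follow chroman-2-one numbering; primed atoms belong to the tetraoxygenated unit. The ring B lactone (O1'–C2'(=O)–C3'–C4'–C4a'–C8a') is treated as the Baeyer–Villiger product of a 3-aryl-indan-1-one, so that the C2'–C3' bond becomes the acyl–CH2 bond of a five-membered ketone. A rhodium–BINAP hydroacylation of an achiral ortho-(1-arylvinyl)benzaldehyde adds the aldehyde C–H across the future C3'=C4' alkene: in one operation it closes the ring through C2'–C3' and sets the diarylmethine centre C4'. C4' then steers C3' (hydrogenation), a peracid inserts O1', and a carbene-catalysed [4+2] annulation with an ortho-quinone methide builds the ring A lactone together with C3 and C4.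

Key step: step 4

Remark: the target is read as 3S,4R,3'S,4'R, with the C3–C3' bond cis to the 4-aryl group on both lactone rings; this is taken to be the kinetically controlled, base-labile arrangement, so no strong base follows its installation.
Remark: (R)-BINAP in step 4 is assumed to give the sense of induction drawn; the antipode would be used if a model run shows the opposite sense. For the triazolium salt in step 10, the sense of induction is to be established in a model run.
Remark: boronate 5 is taken as a catalogue compound.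

Step 1
Reactants: 1 1,2,3,4-tetramethoxybenzene
Product: 3 2,3,4,5-tetramethoxybenzaldehyde, via chloro(methoxy)methyl arene 2 (not isolated)
Conditions: Cl2CHOMe, TiCl4, CH2Cl2, 0 °C; then H2O
Reagents that add atoms: dichloromethyl methyl ether, COC(Cl)Cl; water, O
Why: Rieche formylation (electrophilic aromatic substitution) at one of the two equivalent free positions of the electron-rich arene; the chloro ether 2 is hydrolysed on work-up.

Step 2
Reactants: 3 2,3,4,5-tetramethoxybenzaldehyde
Product: 4 2-bromo-3,4,5,6-tetramethoxybenzaldehyde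
Conditions: NBS, MeCN, 25 °C
Reagents that add atoms: N-bromosuccinimide, BrN1C(=O)CCC1=O
Why: Electrophilic aromatic bromination at the only free ring position, which is activated by an ortho and a para methoxy group.

Step 3
Reactants: 4 2-bromo-3,4,5,6-tetramethoxybenzaldehyde; 5 2-[1-(4-methoxyphenyl)ethenyl]-4,4,5,5-tetramethyl-1,3,2-dioxaborolane
Product: 6 2,3,4,5-tetramethoxy-6-[1-(4-methoxyphenyl)ethenyl]benzaldehyde
Conditions: Pd(OAc)2 (3 mol%), SPhos (6 mol%), K3PO4, toluene/H2O, 90 °C
Reagents that add atoms: none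
Why: Suzuki–Miyaura coupling; the ortho formyl group speeds oxidative addition, the biaryl phosphine copes with the two ortho substituents, and the aldehyde has no enolisable position.

Step 4
Reactants: 6 2,3,4,5-tetramethoxy-6-[1-(4-methoxyphenyl)ethenyl]benzaldehyde
Product: 7 (3R)-4,5,6,7-tetramethoxy-3-(4-methoxyphenyl)-2,3-dihydro-1H-inden-1-one
Conditions: [Rh(nbd)2]BF4 (5 mol%), (R)-BINAP (5.5 mol%), pre-hydrogenated to strip nbd, CH2Cl2, 25 °C
Reagents that add atoms: none
Why: Oxidative addition of the aldehyde C–H bond to the cationic monovalent rhodium–BINAP fragment gives an acyl rhodium hydride held by the neighbouring alkene; hydride insertion at the internal, diaryl-substituted alkene carbon (future C4') gives a six-membered acyl alkyl rhodacycle, and C–C reductive elimination joins the acyl carbon (future C2') to the former CH2 terminus (future C3'). The closest known reaction is the Rh/BINAP-catalysed enantioselective intramolecular hydroacylation of 2-(alk-1-en-2-yl)benzaldehydes to 3-substituted indan-1-ones. The five-membered carbocycle closes in an endo sense (both alkene carbons become ring members), which the metallacycle pathway allows. C4' is the only new stereocentre and is set in the hydride insertion by the chiral diphosphine, which must tell the anisyl group from the hexasubstituted aryl group; the 3R ketone is expected. The step needs cyclisation to outrun decarbonylation and rhodium to end on the terminal carbon: alkene chelation favours the former, the 1,1-disubstitution (a four-membered ring with a quaternary centre otherwise) secures the latter, and the lack of allylic hydrogen excludes alkene isomerisation.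

Step 5
Reactants: 7 (3R)-4,5,6,7-tetramethoxy-3-(4-methoxyphenyl)-2,3-dihydro-1H-inden-1-one; 8 glyoxylic acid monohydrate
Product: 9 (2E)-2-[(1R)-4,5,6,7-tetramethoxy-1-(4-methoxyphenyl)-3-oxo-1,3-dihydro-2H-inden-2-ylidene]acetic acid
Conditions: H2SO4 (cat.), 1,4-dioxane, 80 °C
Reagents that add atoms: none
Why: Acid-catalysed crossed aldol condensation (Claisen–Schmidt type) at C2, the only enolisable position, with a non-enolisable aldehyde; dehydration gives the conjugated alkylidene (its geometry has no consequence) and the aryl-bearing centre is not touched under acid.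

Step 6
Reactants: 9 (2E)-2-[(1R)-4,5,6,7-tetramethoxy-1-(4-methoxyphenyl)-3-oxo-1,3-dihydro-2H-inden-2-ylidene]acetic acid
Product: 10 2-[(1R,2R)-4,5,6,7-tetramethoxy-1-(4-methoxyphenyl)-3-oxo-2,3-dihydro-1H-inden-2-yl]acetic acid
Conditions: H2 (1 atm), Pd/C (5 mol%), EtOAc, 20 °C; crude product taken on at once
Reagents that add atoms: none
Why: Heterogeneous syn hydrogenation of the electron-poor exocyclic alkene; allylic strain with the carboxymethylidene group holds the neighbouring aryl group pseudoaxial, so hydrogen arrives on the opposite face and the new centre (future C3') becomes 2R with the side chain cis to the aryl group.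

Step 7
Reactants: 10 2-[(1R,2R)-4,5,6,7-tetramethoxy-1-(4-methoxyphenyl)-3-oxo-2,3-dihydro-1H-inden-2-yl]acetic acid
Product: 11 2-[(3R,4R)-5,6,7,8-tetramethoxy-4-(4-methoxyphenyl)-2-oxo-3,4-dihydro-2H-chromen-3-yl]acetic acid
Conditions: mCPBA (1.5 equiv), CH2Cl2, 0 → 20 °C
Reagents that add atoms: 3-chloroperbenzoic acid, OOC(=O)c1cccc(Cl)c1
Why: Baeyer–Villiger oxidation; the electron-rich aryl carbon (ortho and para methoxy) should migrate in preference to the secondary alkyl carbon that carries the electron-poor carboxymethyl group, the α-centre is not involved so the cis relation is kept, and O1' enters as the fifth oxygen of ring B.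

Step 8
Reactants: 12 2-hydroxy-4,6-dimethoxybenzaldehyde; 13 (4-methoxyphenyl)magnesium bromide
Product: 14 2-[hydroxy(4-methoxyphenyl)methyl]-3,5-dimethoxyphenol (racemic)
Conditions: 13 (2.2 equiv), THF, 0 °C; then H2O (pH 7); used crude
Reagents that add atoms: none
Why: Grignard addition; the first equivalent deprotonates the phenol and the second adds to the magnesium-chelated aldehyde, giving a racemic carbinol centre that is erased in step 10.

Step 9
Reactants: 14 2-[hydroxy(4-methoxyphenyl)methyl]-3,5-dimethoxyphenol; 15 sodium 4-methylbenzenesulfinate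
Product: 16 3,5-dimethoxy-2-[(4-methoxyphenyl)(4-methylbenzenesulfonyl)methyl]phenol (racemic)
Conditions: 15 (3 equiv), HCO2H/H2O, 25 °C
Reagents that add atoms: none
Why: Acid-promoted SN1 substitution; the benzhydrol ionises to the stabilised benzylic cation (protonated ortho-quinone methide), which excess sulfinate captures at sulfur to give a bench-stable quinone methide precursor.

Step 10
Reactants: 11 2-[(3R,4R)-5,6,7,8-tetramethoxy-4-(4-methoxyphenyl)-2-oxo-3,4-dihydro-2H-chromen-3-yl]acetic acid; 16 3,5-dimethoxy-2-[(4-methoxyphenyl)(4-methylbenzenesulfonyl)methyl]phenol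
Product: 19 (3S,4R)-5,7-dimethoxy-4-(4-methoxyphenyl)-3-[(3S,4R)-5,6,7,8-tetramethoxy-4-(4-methoxyphenyl)-2-oxo-3,4-dihydro-2H-chromen-3-yl]-3,4-dihydro-2H-chromen-2-one, via acyl imidazole 17 (not isolated), via ortho-quinone methide 18 (not isolated)
Conditions: 1,1'-carbonyldiimidazole, THF, 25 °C; then 16, cis-2-mesityl-5a,10b-dihydro-4H,6H-indeno[2,1-b][1,2,4]triazolo[4,3-d][1,4]oxazin-2-ium tetrafluoroborate (10 mol%, using the enantiomer that gives 19), Cs2CO3, THF, 25 °C
Reagents that add atoms: none
Why: Carbene-catalysed formal [4+2] annulation: the carbene is acylated by 17, deprotonation gives the Z azolium enolate, this adds through an endo transition state to the ortho-quinone methide 18 released from 16, and the phenoxide lactonises with loss of the carbene, so that C3–C4 and O1–C2 form with the cis relation typical of this annulation while the chiral triazolium salt selects the enolate face leading to 3S,4R.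

Step 11
Reactants: 19 (3S,4R)-5,7-dimethoxy-4-(4-methoxyphenyl)-3-[(3S,4R)-5,6,7,8-tetramethoxy-4-(4-methoxyphenyl)-2-oxo-3,4-dihydro-2H-chromen-3-yl]-3,4-dihydro-2H-chromen-2-one
Product: 20 (3S,4R)-5,7-dihydroxy-4-(4-hydroxyphenyl)-3-[(3S,4R)-5,6,7,8-tetrahydroxy-4-(4-hydroxyphenyl)-2-oxo-3,4-dihydro-2H-chromen-3-yl]-3,4-dihydro-2H-chromen-2-one
Conditions: BBr3 (16 equiv), CH2Cl2, −78 → 0 °C; then degassed H2O
Reagents that add atoms: none
Why: Lewis-acid ether cleavage (bromide attacks the methyl group of each boron-complexed ether); the low temperature and absence of base should leave both lactones and the α-centres C3 and C3' untouched, and hydrolysis of the aryl borates frees the eight phenols.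

**Compound list**

1 | 1,2,3,4-tetramethoxybenzene | COc1ccc(OC)c(OC)c1OC | starting material
2 | 1-[chloro(methoxy)methyl]-2,3,4,5-tetramethoxybenzene | COC(Cl)c1cc(OC)c(OC)c(OC)c1OC | intermediate
3 | 2,3,4,5-tetramethoxybenzaldehyde | O=Cc1cc(OC)c(OC)c(OC)c1OC | intermediate
4 | 2-bromo-3,4,5,6-tetramethoxybenzaldehyde | O=Cc1c(Br)c(OC)c(OC)c(OC)c1OC | intermediate
5 | 2-[1-(4-methoxyphenyl)ethenyl]-4,4,5,5-tetramethyl-1,3,2-dioxaborolane | C=C(B1OC(C)(C)C(C)(C)O1)c1ccc(OC)cc1 | starting material
6 | 2,3,4,5-tetramethoxy-6-[1-(4-methoxyphenyl)ethenyl]benzaldehyde | O=Cc1c(C(=C)c2ccc(OC)cc2)c(OC)c(OC)c(OC)c1OC | intermediate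
7 | (3R)-4,5,6,7-tetramethoxy-3-(4-methoxyphenyl)-2,3-dihydro-1H-inden-1-one | O=C1C[C@H](c2ccc(OC)cc2)c2c(OC)c(OC)c(OC)c(OC)c21 | intermediate
8 | glyoxylic acid monohydrate (2,2-dihydroxyacetic acid) | OC(O)C(=O)O | starting material
9 | (2E)-2-[(1R)-4,5,6,7-tetramethoxy-1-(4-methoxyphenyl)-3-oxo-1,3-dihydro-2H-inden-2-ylidene]acetic acid | OC(=O)/C=C1/C(=O)c2c(OC)c(OC)c(OC)c(OC)c2[C@H]1c1ccc(OC)cc1 | intermediate
10 | 2-[(1R,2R)-4,5,6,7-tetramethoxy-1-(4-methoxyphenyl)-3-oxo-2,3-dihydro-1H-inden-2-yl]acetic acid (cis) | OC(=O)C[C@H]1C(=O)c2c(OC)c(OC)c(OC)c(OC)c2[C@H]1c1ccc(OC)cc1 | intermediate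
11 | 2-[(3R,4R)-5,6,7,8-tetramethoxy-4-(4-methoxyphenyl)-2-oxo-3,4-dihydro-2H-chromen-3-yl]acetic acid (cis) | OC(=O)C[C@H]1C(=O)Oc2c(OC)c(OC)c(OC)c(OC)c2[C@H]1c1ccc(OC)cc1 | intermediate
12 | 2-hydroxy-4,6-dimethoxybenzaldehyde | O=Cc1c(O)cc(OC)cc1OC | starting material
13 | (4-methoxyphenyl)magnesium bromide | COc1ccc([Mg]Br)cc1 | starting material
14 | 2-[hydroxy(4-methoxyphenyl)methyl]-3,5-dimethoxyphenol (racemic) | OC(c1ccc(OC)cc1)c1c(O)cc(OC)cc1OC | intermediate
15 | sodium 4-methylbenzenesulfinate | [Na+].[O-]S(=O)c1ccc(C)cc1 | starting material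
16 | 3,5-dimethoxy-2-[(4-methoxyphenyl)(4-methylbenzenesulfonyl)methyl]phenol (racemic) | Cc1ccc(cc1)S(=O)(=O)C(c1ccc(OC)cc1)c1c(O)cc(OC)cc1OC | intermediate
17 | (3R,4R)-3-[2-(1H-imidazol-1-yl)-2-oxoethyl]-5,6,7,8-tetramethoxy-4-(4-methoxyphenyl)-3,4-dihydro-2H-chromen-2-one | O=C(C[C@H]1C(=O)Oc2c(OC)c(OC)c(OC)c(OC)c2[C@H]1c1ccc(OC)cc1)n1ccnc1 | intermediate
18 | 3,5-dimethoxy-6-[(4-methoxyphenyl)methylidene]cyclohexa-2,4-dien-1-one | O=C1C=C(OC)C=C(OC)C1=Cc1ccc(OC)cc1 | intermediate
19 | (3S,4R)-5,7-dimethoxy-4-(4-methoxyphenyl)-3-[(3S,4R)-5,6,7,8-tetramethoxy-4-(4-methoxyphenyl)-2-oxo-3,4-dihydro-2H-chromen-3-yl]-3,4-dihydro-2H-chromen-2-one | O=C1Oc2cc(OC)cc(OC)c2[C@@H](c2ccc(OC)cc2)[C@H]1[C@H]1C(=O)Oc2c(OC)c(OC)c(OC)c(OC)c2[C@H]1c1ccc(OC)cc1 | intermediate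
20 | (3S,4R)-5,7-dihydroxy-4-(4-hydroxyphenyl)-3-[(3S,4R)-5,6,7,8-tetrahydroxy-4-(4-hydroxyphenyl)-2-oxo-3,4-dihydro-2H-chromen-3-yl]-3,4-dihydro-2H-chromen-2-one | O=C1Oc2cc(O)cc(O)c2[C@@H](c2ccc(O)cc2)[C@H]1[C@H]1C(=O)Oc2c(O)c(O)c(O)c(O)c2[C@H]1c1ccc(O)cc1 | target

**Total step count:** 11. **Longest linear sequence:** 9 (steps 1 to 7, 10 and 11).

**Steps most likely to fail**

1. Step 10. The chiral carbene and the β-stereocentre of the enolate may be mismatched and give poor facial selectivity. Enolate formation next to a branched carbon may be slow, and the carbonate base may epimerise the cis lactone B. The fallback sets out from 11 (using 14) and returns at 19. Acid 11 is converted through its pivalic mixed anhydride (t-BuCOCl, Et3N; then the lithium salt of (4S)-4-benzyl-1,3-oxazolidin-2-one) into the N-acyl oxazolidinone F1. Its chlorotitanium Z enolate (TiCl4, i-Pr2NEt, CH2Cl2, −78 °C) is alkylated in an SN1 manner by the benzhydryl cation generated from 14 with TiCl4. The auxiliary fixes C3, and the adduct with the required C4 configuration, the open-chain phenol F2, is separated. Warming F2 with 4-(dimethylamino)pyridine in toluene lactonises the phenol onto the imide with loss of the auxiliary and gives 19.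

2. Step 4. The acyl rhodium hydride may decarbonylate before it cyclises, or the catalyst may discriminate poorly between the two aryl groups of the twisted alkene. The fallback sets out from 6 and returns at 7. The same C2'–C3' ring closure is run with an achiral, more robust hydroacylation catalyst ([Rh(dppe)]ClO4, or CoCl2/dppp/Zn) to give the racemic indanone F3. Dehydrogenation (2-iodoxybenzoic acid, DMSO, 70 °C) gives the indenone F4. C4' is then set separately by copper hydride conjugate reduction (Cu(OAc)2, (R)-DTBM-SEGPHOS, polymethylhydrosiloxane; ligand antipode chosen for 3R) to return 7.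

3. Step 7. The cis-2,3-disubstituted ketone may epimerise through its enol before the oxygen is inserted. The alkyl carbon may migrate instead of the aryl carbon, and the peracid may oxidise the tetramethoxyarene. The fallback sets out from 7 and returns at 11. The oxygen is inserted first, on the configurationally robust ketone 7 (mCPBA), to give the lactone F5. Its lithium enolate (LiN(SiMe3)2, THF, −78 °C) is alkylated with tert-butyl bromoacetate anti to the aryl group, giving the trans ester F6. Double deprotonation (LiN(i-Pr)2, 2.2 equiv, −78 °C) and a quench with 2,6-di-tert-butyl-4-methylphenol protonates the lactone enolate opposite the pseudoaxial aryl group and gives the cis ester F7. CF3CO2H in CH2Cl2 then removes the tert-butyl group to give 11.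

**Further compounds**

F1 | step 10 | (4S)-4-benzyl-3-{2-[(3R,4R)-5,6,7,8-tetramethoxy-4-(4-methoxyphenyl)-2-oxo-3,4-dihydro-2H-chromen-3-yl]acetyl}-1,3-oxazolidin-2-one | O=C(C[C@H]1C(=O)Oc2c(OC)c(OC)c(OC)c(OC)c2[C@H]1c1ccc(OC)cc1)N1[C@@H](Cc2ccccc2)COC1=O
F2 | step 10 | (4S)-4-benzyl-3-[(2S,3R)-3-(2-hydroxy-4,6-dimethoxyphenyl)-3-(4-methoxyphenyl)-2-[(3S,4R)-5,6,7,8-tetramethoxy-4-(4-methoxyphenyl)-2-oxo-3,4-dihydro-2H-chromen-3-yl]propanoyl]-1,3-oxazolidin-2-one | O=C(N1[C@@H](Cc2ccccc2)COC1=O)[C@@H]([C@H](c1ccc(OC)cc1)c1c(O)cc(OC)cc1OC)[C@H]1C(=O)Oc2c(OC)c(OC)c(OC)c(OC)c2[C@H]1c1ccc(OC)cc1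
F3 | step 4 | 4,5,6,7-tetramethoxy-3-(4-methoxyphenyl)-2,3-dihydro-1H-inden-1-one (racemic) | O=C1CC(c2ccc(OC)cc2)c2c(OC)c(OC)c(OC)c(OC)c21
F4 | step 4 | 4,5,6,7-tetramethoxy-3-(4-methoxyphenyl)-1H-inden-1-one | O=C1C=C(c2ccc(OC)cc2)c2c(OC)c(OC)c(OC)c(OC)c21
F5 | step 7 | (4R)-5,6,7,8-tetramethoxy-4-(4-methoxyphenyl)-3,4-dihydro-2H-chromen-2-one | O=C1C[C@H](c2ccc(OC)cc2)c2c(OC)c(OC)c(OC)c(OC)c2O1
F6 | step 7 | tert-butyl 2-[(3S,4R)-5,6,7,8-tetramethoxy-4-(4-methoxyphenyl)-2-oxo-3,4-dihydro-2H-chromen-3-yl]acetate (trans) | CC(C)(C)OC(=O)C[C@@H]1C(=O)Oc2c(OC)c(OC)c(OC)c(OC)c2[C@H]1c1ccc(OC)cc1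
F7 | step 7 | tert-butyl 2-[(3R,4R)-5,6,7,8-tetramethoxy-4-(4-methoxyphenyl)-2-oxo-3,4-dihydro-2H-chromen-3-yl]acetate (cis) | CC(C)(C)OC(=O)C[C@H]1C(=O)Oc2c(OC)c(OC)c(OC)c(OC)c2[C@H]1c1ccc(OC)cc1
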